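We start from a small charge of reagent: 1.80 reagent per substrate, where the path to target takes two.

common to all: reagent 0.198 M

| run | substrate | remark | time |
|---|---|---|---|
| north | 0.11 M | run made earlier |  |
| north-east | 0.17 M | run made earlier |  |
| dawn | 0.11 M | everything together in a closed stirred flask, run for 4.0 d | 4.0 d |
| dusk | 0.11 M | a single well-mixed tank run continuously and read at steady state, 4.0 d in it on average |  |
| summer | 0.11 M (fed, over 4.00 d) | a stirred flask in which substrate is dosed at a steady rate over 4.00 d without added volume, worked up at 4.0 d | 4.0 d |
| autumn | 0.11 M | a single well-mixed tank run continuously and read at steady state, 40.0 d in it on average |  |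

- north (time / d: target / %, substrate / %): 0.417: 0, 78.8; 0.833: 1.3, 64.1; 1.25: 5.1, 53.0; 1.67: 5.4, 45.6; 2.08: 7.9, 41.2; 2.50: 10.4, 35.6
- north-east (time / h: target / %, substrate / %): 2.50: 0, 94.6; 4.00: 1.3, 89.5; 6.00: 0.5, 86.9; 10.0: 0, 79.1; 20.0: 1.8, 66.6; 30.0: 4.0, 57.6

(readings scatter by 1 percentage point)

- the stated concentrations are those of everything mixed, before any reaction; amounts are the same in each set-up
- the numbers in the tables scatter by 1 percentage point (one standard deviation)
- steps thought possible: substrate + reagent -> intermediate A; reagent + intermediate A -> intermediate B; intermediate B <-> target
- the feed brings no volume worth counting
- the earlier runs were made in a closed, stirred flask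

* the set-up with the highest amount of target at the outlet or at the end, in percent of the substrate put in ("none" if the first two lie within 2 percentage points) (dawn / dusk / summer / autumn / none)
* amount of target at the outlet or at the end, in percent of the substrate put in, dawn
* amount of target at the outlet or at the end, in percent of the substrate put in, dusk
* amount of target at the outlet or at the end, in percent of the substrate put in, summer
* amount of target at the outlet or at the end, in percent of the substrate put in, autumn

How far can the reagent carry the substrate? Counted in fractions of the substrate charge, reagent spent equals substrate reacted plus the passed share, meaning intermediate B and target together, which have taken a second reagent. The passed share cannot exceed the substrate reacted, so its largest value is 90.0%, the reagent per substrate divided by two. This is our second-step ceiling, and it makes the reagent the limiting reagent of the full path.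

Is that ceiling what holds target down over these days? The north run, with the same charge, read 10.4% target at 2.50 d, which is 0.116 of the ceiling. Its substrate read 35.6%, so even with every reacted substrate passed, the north run had spent 129% of the substrate charge in reagent at that time, less than the 180% charged, and we turn to time.

Does time differ between the set-ups? Autumn's tank gives 40.0 d on average against 4.0 d for dawn, a ratio of 10.0, so we put autumn first. The tables of the north and north-east runs give target and substrate, with no column for intermediate B, so our reckoning stops at this order and this ceiling.

The forecast gave dawn 18.5%, dusk 16%, summer 10.5% and autumn 46% (range 26% to 57%), with the words “Autumn is clearly best”.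

    substrate + reagent → intermediate A (k = 0.130 /M/h)
    reagent + intermediate A → intermediate B (k = 0.220 /M/h)
    intermediate B ⇌ target (K = 0.780, k = 0.0220 /h)

Autumn gives 30.1% target, ahead of dawn at 19.2%, dusk at 13.4% and summer at 9.85%. Autumn's tank holds reagent equal to 29.6% of the substrate charge and 19.7% substrate, so the balance gives a passed share of 70.1%, below the ceiling of 90.0%. Dusk's tank holds 23.5% intermediate B and 13.4% target, a passed share of 36.9%, and with reagent equal to 88.3% of the substrate charge the balance puts substrate reacted in dusk at 54.8%.

The data stem from a simulated flask from invented constants; the scatter is artificial.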